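**Plan**
- Retrosynthesis: cut both aryl–C(=O) bonds (double Friedel–Crafts, back to all-trans 3,4-diphenylcyclobutane-1,2-dicarboxylic acid), then C3–Ph (conjugate addition), then C4–Ph (anti-SN2′ opening of a β-lactone), and last the ring bond C1–C2.
- Enabling feature: ring carbons C1 and C2 are adjacent and each carries one exocyclic carbonyl carbon, while C4 (next to C1) and C3 carry the phenyls. These six carbons map onto C3, C6, C4, C5, the lactone C2(=O) and the ester carbon of methyl 2-pyranone-6-carboxylate, so C1–C2 is the pyrone C3–C6 bond.
- Forward: the pyranone is photoisomerised to a cyclobutene cis-fused to a β-lactone (the only ring-forming event). One equivalent of a phenylcopper reagent opens the lactone, a second adds to the resulting cyclobutenoate, and the two carboxyl carbons become the aryl ketones.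
- Stereochemistry: the cis fusion fixes the lactone face, anti-SN2′ puts C4–Ph trans to the C1 carboxyl, and C3–Ph enters anti to C4–Ph. C2 is set by base equilibration to the all-trans isomer.
- Absolute configuration comes from resolving the half-ester as a 1-phenylethylammonium salt; the non-enolisable phenyl-bearing carbons then hold it.

Key step: step 2

Remark: the photochemical step gives a racemate, so every compound between it and the resolution is racemic; these carry the prefix rac- and their SMILES show the enantiomer that leads to the target.
Assumption: the 1-phenylethylamine enantiomer is taken to be the one with which the less soluble salt of the racemic half-ester holds the (1R,2R,3S,4S)-acid; a crystal structure of the salt would show the pairing, and both enantiomers of the amine are equally available.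

**Step 1**
Reactants: 1 2-oxo-2H-pyran-6-carboxylic acid
Product: 2 methyl 2-oxo-2H-pyran-6-carboxylate
Conditions: MeOH, H2SO4 (cat.), reflux
Reagents that add atoms: methanol, CO
Why: Fischer esterification, which the 2-pyranone ring should tolerate as it does in the standard preparation of methyl coumalate from coumalic acid; no stereocentre is involved.

**Step 2**
Reactants: 2 methyl 2-oxo-2H-pyran-6-carboxylate
Product: 3 rac-methyl (1S,4R)-3-oxo-2-oxabicyclo[2.2.0]hex-5-ene-1-carboxylate
Conditions: hν (300 nm, Pyrex), dry degassed CH2Cl2 (0.02 M), −10 °C, FEP flow reactor; concentrated below 0 °C, taken up in THF and used crude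
Reagents that add atoms: none
Why: Singlet excitation of the pyranone chromophore sets off a disrotatory 4π electrocyclisation of the ring-locked s-cis diene C3=C4–C5=C6, which forms the pyrone C3–C6 σ bond (C1–C2 of the target) and leaves C4=C5 as the cyclobutene double bond. The closest known reaction type is the photochemical valence isomerisation of 2-pyranone and of its 5-carboxylate to 2-oxabicyclo[2.2.0]hex-5-en-3-ones, here applied to the 6-carboxylate. The cyclobutene closes by this photochemically allowed disrotatory 4π mode, and the same bond turns the six-membered lactone into the fused 2-oxetanone, so no further ring-forming event is needed. Both new stereocentres, C1 (from pyrone C6, carrying O and CO2Me) and C4 (from pyrone C3, carrying H), are controlled by the disrotatory motion inside the ring, which can only give the cis-fused bicycle; the flat, achiral pyrone offers no facial bias, so the product is racemic. The step needs valence isomerisation to win over the reversible α-cleavage to a ketene and over secondary photodecarboxylation: the aprotic solvent lets the ketene fall back to 2, and the product, having lost the conjugated pyranone chromophore, should be transparent at 300 nm and accumulate. The ester is a spectator on one diene terminus and already sits on the carbon that becomes C2 of the target.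

**Step 3**
Reactants: 3 rac-methyl (1S,4R)-3-oxo-2-oxabicyclo[2.2.0]hex-5-ene-1-carboxylate; 4 phenylmagnesium bromide (first equivalent, for the lactone opening)
Product: 6 rac-(1R,2S,3S,4S)-2-(methoxycarbonyl)-3,4-diphenylcyclobutane-1-carboxylic acid, via cyclobutene magnesium carboxylate 5 (not isolated)
Conditions: CuBr·SMe2 (20 mol %), PhMgBr (3.0 equiv in all, two consumed, slow addition), THF, −78 → −30 °C; 1 M HCl, 0 °C
Reagents that add atoms: phenylmagnesium bromide (second equivalent, for the conjugate addition), Br[Mg]c1ccccc1
Why: Copper-catalysed anti-SN2′ substitution of the strained β-vinyl β-lactone should use one equivalent of the Grignard reagent to place phenyl on C5 of 3 (C4 of the target) on the face away from the lactone bridge, trans to the carboxylate it releases, and move the double bond into conjugation with the ester; the strained cyclobutenoate 5 then takes the second phenyl from a second equivalent by copper-catalysed conjugate addition anti to the neighbouring phenyl, at a temperature where thermal ring opening of the cyclobutene is slow, and protonation of the ester enolate from its open face on work-up is expected to give mainly the C2 epimer 6, which the next step corrects.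

**Step 4**
Reactants: 6 rac-(1R,2S,3S,4S)-2-(methoxycarbonyl)-3,4-diphenylcyclobutane-1-carboxylic acid
Product: 7 rac-(1R,2R,3S,4S)-2-(methoxycarbonyl)-3,4-diphenylcyclobutane-1-carboxylic acid
Conditions: NaOMe (3 equiv), MeOH, 65 °C; then 1 M HCl
Reagents that add atoms: none
Why: Thermodynamic epimerisation through the ester enolate at C2 (methoxide on a methyl ester, so transesterification is invisible) should drain the material into the all-trans isomer, in which every substituent is trans to both neighbours, while the carboxylate-bearing C1 and the phenyl-bearing C3 and C4 do not enolise.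

**Step 5**
Reactants: 7 rac-(1R,2R,3S,4S)-2-(methoxycarbonyl)-3,4-diphenylcyclobutane-1-carboxylic acid; 8 1-phenylethylamine, whichever enantiomer crystallises with the (1R,2R,3S,4S)-acid
Product: 9 1-phenylethylammonium (1R,2R,3S,4S)-2-(methoxycarbonyl)-3,4-diphenylcyclobutane-1-carboxylate
Conditions: 8 (1.0 equiv), EtOH, 75 → 20 °C; recrystallisation from EtOH to constant rotation
Reagents that add atoms: none
Why: Classical resolution by diastereomeric salt crystallisation, for which a rigid acid carrying two phenyl groups is well suited; a crystal structure of the salt would tie the configuration of the acid to the known centre of the amine.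

**Step 6**
Reactants: 9 1-phenylethylammonium (1R,2R,3S,4S)-2-(methoxycarbonyl)-3,4-diphenylcyclobutane-1-carboxylate
Product: 10 (1R,2R,3S,4S)-3,4-diphenylcyclobutane-1,2-dicarboxylic acid
Conditions: 2 M NaOH aq, MeOH/THF, 60 °C; MTBE wash to remove the amine; HCl to pH 1
Reagents that add atoms: sodium hydroxide, [Na+].[OH-]
Why: Saponification of the methyl ester; hot base cannot erode the all-trans arrangement because it is the thermodynamic one and the phenyl-bearing carbons are not acidic.

**Step 7**
Reactants: 10 (1R,2R,3S,4S)-3,4-diphenylcyclobutane-1,2-dicarboxylic acid; 11 1,3-dimethoxybenzene (first equivalent)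
Product: 13 [(1R,2R,3S,4S)-3,4-diphenylcyclobutane-1,2-diyl]bis[(2,4-dimethoxyphenyl)methanone], via diacid dichloride 12 (not isolated)
Conditions: (COCl)2 (3 equiv), DMF (cat.), CH2Cl2, 0 °C → rt, evaporate; then 11 (4 equiv in all, two consumed), AlCl3 (3 equiv), CH2Cl2, 0 °C → rt; cold 1 M HCl
Reagents that add atoms: 1,3-dimethoxybenzene (second equivalent, for the second acid chloride), COc1cccc(OC)c1
Why: Double Friedel–Crafts acylation, one molecule of 1,3-dimethoxybenzene per acid chloride, at its C4 (para to one methoxy, ortho to the other); each acid chloride is trans to its neighbouring phenyl, so intramolecular acylation would need a trans-fused bicyclo[3.2.0] ring and should not compete with the activated external arene, and any partial loss of an ortho methyl ether to AlCl3 is harmless because the next step removes all four.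

**Step 8**
Reactants: 13 [(1R,2R,3S,4S)-3,4-diphenylcyclobutane-1,2-diyl]bis[(2,4-dimethoxyphenyl)methanone]
Product: 14 [(1R,2R,3S,4S)-3,4-diphenylcyclobutane-1,2-diyl]bis[(2,4-dihydroxyphenyl)methanone]
Conditions: BBr3 (8 equiv), CH2Cl2, −78 °C → rt; H2O, 0 °C
Reagents that add atoms: none
Why: Boron tribromide cleavage of the four aryl methyl ethers, helped at the ortho positions by chelation to the ketone; if the ketone α-centres enolise they return to the all-trans arrangement, which is the thermodynamic one.

**Compound list**
1 | 2-oxo-2H-pyran-6-carboxylic acid | O=C(O)c1cccc(=O)o1 | starting material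
2 | methyl 2-oxo-2H-pyran-6-carboxylate | COC(=O)c1cccc(=O)o1 | intermediate
3 | rac-methyl (1S,4R)-3-oxo-2-oxabicyclo[2.2.0]hex-5-ene-1-carboxylate (cis-fused) | O=C1O[C@@]2(C(=O)OC)C=C[C@@H]12 | intermediate
4 | phenylmagnesium bromide (commercial THF solution, or from bromobenzene and Mg) | Br[Mg]c1ccccc1 | starting material
5 | bromomagnesium rac-(1R,4S)-2-(methoxycarbonyl)-4-phenylcyclobut-2-ene-1-carboxylate (phenyl trans to carboxylate) | Br[Mg]OC(=O)[C@H]1C(C(=O)OC)=C[C@@H]1c1ccccc1 | intermediate
6 | rac-(1R,2S,3S,4S)-2-(methoxycarbonyl)-3,4-diphenylcyclobutane-1-carboxylic acid (ester cis to both neighbours, phenyls trans) | OC(=O)[C@H]1[C@@H](C(=O)OC)[C@@H](c2ccccc2)[C@@H]1c1ccccc1 | intermediate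
7 | rac-(1R,2R,3S,4S)-2-(methoxycarbonyl)-3,4-diphenylcyclobutane-1-carboxylic acid (all-trans) | OC(=O)[C@H]1[C@H](C(=O)OC)[C@@H](c2ccccc2)[C@@H]1c1ccccc1 | intermediate
8 | 1-phenylethylamine (one enantiomer; amine stereocentre left unspecified in the SMILES of 8 and 9) | CC(N)c1ccccc1 | starting material
9 | 1-phenylethylammonium (1R,2R,3S,4S)-2-(methoxycarbonyl)-3,4-diphenylcyclobutane-1-carboxylate | [O-]C(=O)[C@H]1[C@H](C(=O)OC)[C@@H](c2ccccc2)[C@@H]1c1ccccc1.CC([NH3+])c1ccccc1 | intermediate
10 | (1R,2R,3S,4S)-3,4-diphenylcyclobutane-1,2-dicarboxylic acid (all-trans) | OC(=O)[C@H]1[C@H](C(=O)O)[C@@H](c2ccccc2)[C@@H]1c1ccccc1 | intermediate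
11 | 1,3-dimethoxybenzene | COc1cccc(OC)c1 | starting material
12 | (1R,2R,3S,4S)-3,4-diphenylcyclobutane-1,2-dicarbonyl dichloride | ClC(=O)[C@H]1[C@H](C(Cl)=O)[C@@H](c2ccccc2)[C@@H]1c1ccccc1 | intermediate
13 | [(1R,2R,3S,4S)-3,4-diphenylcyclobutane-1,2-diyl]bis[(2,4-dimethoxyphenyl)methanone] | O=C(c1ccc(OC)cc1OC)[C@H]1[C@H](C(=O)c2ccc(OC)cc2OC)[C@@H](c2ccccc2)[C@@H]1c1ccccc1 | intermediate
14 | [(1R,2R,3S,4S)-3,4-diphenylcyclobutane-1,2-diyl]bis[(2,4-dihydroxyphenyl)methanone] | O=C(c1ccc(O)cc1O)[C@H]1[C@H](C(=O)c2ccc(O)cc2O)[C@@H](c2ccccc2)[C@@H]1c1ccccc1 | target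

**Step count**
Total: 8 steps. Longest linear sequence: 8 steps (1 → 14); 4, 8 and 11 are bought.

**Steps most likely to fail**

Step 2. The excited pyranone may partition mainly into the reversible α-cleavage, so that the bicyclic lactone builds up slowly. Long irradiation may then cause secondary photodecarboxylation, and the ester-bearing β-lactone may revert or hydrolyse on concentration. The fallback gives up the pyranone and builds the ring by a head-to-head [2+2] dimerisation. It sets out from 11, which is acylated with cinnamoyl chloride (AlCl3, CH2Cl2, 0 °C) to (E)-1-(2,4-dimethoxyphenyl)-3-phenylprop-2-en-1-one F1. Visible-light triplet sensitisation of this chalcone (iridium photocatalyst, blue LEDs, degassed MeCN) should give mainly the all-trans head-to-head dimer as a racemate, that is 13 together with its mirror image [(1S,2S,3R,4R)-3,4-diphenylcyclobutane-1,2-diyl]bis[(2,4-dimethoxyphenyl)methanone] F2. F2 is removed by preparative chromatography on a chiral stationary phase, and the route is rejoined at 13.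

Step 3. Free Grignard reagent may attack the lactone or ester carbonyl before copper delivers the phenyl. The intermediate trans-cyclobutene may undergo conrotatory ring opening to a dienoate if the second addition is slow, or the second addition may stop short. The fallback separates the two C–Ph bond formations and changes the mechanism of the second. It sets out from 3, which is opened with stoichiometric lithium diphenylcuprate (THF, −78 °C, cold acidic quench) to rac-(1R,4S)-2-(methoxycarbonyl)-4-phenylcyclobut-2-ene-1-carboxylic acid F3, kept cold. F3 is then arylated as its potassium salt by rhodium(I)-catalysed Hayashi–Miyaura 1,4-addition of phenylboronic acid ([Rh(cod)OH]2, dioxane/H2O, 20 °C), anti to the existing phenyl, and the route is rejoined at 6.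

Step 5. The two diastereomeric salts may co-crystallise or oil out, so that crystallisation brings no enrichment. The fallback uses covalent diastereomers and sets out from 7, which is esterified with (R)-pantolactone (DCC, DMAP, CH2Cl2). This gives 1-[(3R)-4,4-dimethyl-2-oxooxolan-3-yl] 2-methyl (1R,2R,3S,4S)-3,4-diphenylcyclobutane-1,2-dicarboxylate F4 and its diastereomer 1-[(3R)-4,4-dimethyl-2-oxooxolan-3-yl] 2-methyl (1S,2S,3R,4R)-3,4-diphenylcyclobutane-1,2-dicarboxylate F5, which are separated by chromatography on silica. Hydrolysis of both ester groups of F4 (LiOH, THF/H2O, 50 °C; HCl) rejoins the route at 10.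

**Further compounds**
F1 | step 2 | (E)-1-(2,4-dimethoxyphenyl)-3-phenylprop-2-en-1-one | COc1ccc(C(=O)/C=C/c2ccccc2)c(OC)c1
F2 | step 2 | [(1S,2S,3R,4R)-3,4-diphenylcyclobutane-1,2-diyl]bis[(2,4-dimethoxyphenyl)methanone] | O=C(c1ccc(OC)cc1OC)[C@@H]1[C@@H](C(=O)c2ccc(OC)cc2OC)[C@H](c2ccccc2)[C@H]1c1ccccc1
F3 | step 3 | rac-(1R,4S)-2-(methoxycarbonyl)-4-phenylcyclobut-2-ene-1-carboxylic acid | OC(=O)[C@H]1C(C(=O)OC)=C[C@@H]1c1ccccc1
F4 | step 5 | 1-[(3R)-4,4-dimethyl-2-oxooxolan-3-yl] 2-methyl (1R,2R,3S,4S)-3,4-diphenylcyclobutane-1,2-dicarboxylate | O=C(O[C@H]1C(=O)OCC1(C)C)[C@H]1[C@H](C(=O)OC)[C@@H](c2ccccc2)[C@@H]1c1ccccc1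
F5 | step 5 | 1-[(3R)-4,4-dimethyl-2-oxooxolan-3-yl] 2-methyl (1S,2S,3R,4R)-3,4-diphenylcyclobutane-1,2-dicarboxylate | O=C(O[C@H]1C(=O)OCC1(C)C)[C@@H]1[C@@H](C(=O)OC)[C@H](c2ccccc2)[C@H]1c1ccccc1
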